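**Plan**

1. Numbering used throughout: oxolane O1, C2 (aryl cis to the C3 arm), C3 (arm carbon C3a), C4 (arm carbon C4a), C5 (aryl trans to the C4 arm). C2 is a benzylic carbon at the aldehyde oxidation level bonded to O1 and C3, and C3a is one reduction away from a formyl carbon. The C3–C3a unit is therefore the imprint of an enol ether that is nucleophilic at C3.
2. Retrosynthesis: after adjusting C3a (CH2OH back to CHO) and the three benzyl ethers, O1–C2 and C2–C3 are cut together. This gives benzylated syringaldehyde and an open-chain silyl ether carrying a methyl enol ether. C3=C3a is then cut (Wittig), C3 is traced to a vinyl group, and C4–C5 is cut as an aldol bond.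
3. Forward: the chain is joined at C4–C5 by an aldol reaction, the auxiliary is reduced off, the primary oxygen is benzylated and the secondary one silylated. The vinyl group is converted via the aldehyde into the enol ether, and the only ring closes in step 9. Reduction and hydrogenolysis finish the synthesis.
4. Stereochemistry: C4 and C5 come from the auxiliary-controlled syn aldol (step 3). C2 and C3 arise in step 9 under control of these two centres and are secured by immediate reduction of the formyl group.

Key step: step 9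

Assumption: the Wittig reaction of step 8 is taken to give 17 as an E/Z mixture. Both isomers converge because C3a ends as a formyl carbon; the E isomer is drawn.

**Step 1**
Reactants: 1 syringaldehyde
Product: 2 4-(benzyloxy)-3,5-dimethoxybenzaldehyde
Conditions: BnBr, K2CO3, DMF, 60 °C
Reagents that add atoms: benzyl bromide, BrCc1ccccc1
Why: Williamson etherification of the phenoxide, the only acidic site, with a primary benzylic bromide; the aldehyde is inert to carbonate.

**Step 2**
Reactants: 3 (S)-4-benzyl-2-oxazolidinone; 4 (E)-crotonyl chloride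
Product: 6 (S)-4-benzyl-3-[(E)-but-2-enoyl]oxazolidin-2-one, via lithium oxazolidinide 5 (not isolated)
Conditions: n-BuLi, THF, −78 °C; then 4, −78 → 0 °C
Reagents that add atoms: none
Why: N-acylation of the lithiated oxazolidinone (standard imide formation), in which the lithium carbamate at −78 °C attacks the acyl chloride carbonyl rather than the conjugate position.

**Step 3**
Reactants: 6 (S)-4-benzyl-3-[(E)-but-2-enoyl]oxazolidin-2-one; 2 4-(benzyloxy)-3,5-dimethoxybenzaldehyde
Product: 9 (S)-4-benzyl-3-[(2S,3S)-3-[4-(benzyloxy)-3,5-dimethoxyphenyl]-2-ethenyl-3-hydroxypropanoyl]oxazolidin-2-one, via boron dienolate 7 (not isolated), via boron aldolate 8 (not isolated)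
Conditions: n-Bu2BOTf, Et3N, CH2Cl2, −78 → 0 °C; 2, −78 → 0 °C; then pH 7 phosphate buffer, MeOH, 30% H2O2, 0 °C
Reagents that add atoms: none
Why: Evans syn aldol of a crotonate imide, in which soft enolisation gives the Z(O) boron dienolate that reacts at its α-carbon through a Zimmerman–Traxler chair with the aldehyde on the face away from the auxiliary benzyl group, which should set the future C4 and C5 as the 2S,3S syn pair.

**Step 4**
Reactants: 9 aldol adduct
Product: 10 (1S,2R)-1-[4-(benzyloxy)-3,5-dimethoxyphenyl]-2-ethenylpropane-1,3-diol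
Conditions: LiBH4, MeOH (1 equiv), THF, 0 °C
Reagents that add atoms: none
Why: Reductive cleavage of the imide with LiBH4 (hydroxyl-assisted hydride attack at the exocyclic carbonyl) should give the 1,3-diol and return the auxiliary without touching the vinyl group or the α-carbon, retro-aldol being slow at 0 °C.

**Step 5**
Reactants: 10 (1S,2R)-1-[4-(benzyloxy)-3,5-dimethoxyphenyl]-2-ethenylpropane-1,3-diol
Product: 12 (1S,2R)-2-[(benzyloxy)methyl]-1-[4-(benzyloxy)-3,5-dimethoxyphenyl]but-3-en-1-ol, via stannylene acetal 11 (not isolated)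
Conditions: Bu2SnO, toluene, reflux (Dean–Stark); then BnBr, Bu4NI (cat.), 90 °C
Reagents that add atoms: benzyl bromide, BrCc1ccccc1
Why: Stannylene-acetal-directed regioselective O-alkylation, in which the six-membered dibutylstannylene acetal raises the nucleophilicity of the less hindered primary oxygen, so that benzylation should occur there and leave the secondary benzylic hydroxyl free.

**Step 6**
Reactants: 12 (1S,2R)-2-[(benzyloxy)methyl]-1-[4-(benzyloxy)-3,5-dimethoxyphenyl]but-3-en-1-ol
Product: 13 {[(1S,2R)-2-[(benzyloxy)methyl]-1-[4-(benzyloxy)-3,5-dimethoxyphenyl]but-3-en-1-yl]oxy}trimethylsilane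
Conditions: TMSCl, imidazole, CH2Cl2, 0 °C
Reagents that add atoms: chlorotrimethylsilane, C[Si](C)(C)Cl
Why: Standard silylation of a secondary alcohol, the trimethylsilyl ether being the silyl ether class that condenses with aldehydes under silyl triflate catalysis in step 9.

**Step 7**
Reactants: 13 trimethylsilyl ether
Product: 15 (2R,3S)-2-[(benzyloxy)methyl]-3-[4-(benzyloxy)-3,5-dimethoxyphenyl]-3-[(trimethylsilyl)oxy]propanal, via ozonide 14 (not isolated)
Conditions: O3, NaHCO3, CH2Cl2, −78 °C (Sudan Red 7B end-point); then PPh3, −78 °C → rt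
Reagents that add atoms: ozone, [O-][O+]=O
Why: Ozonolysis with reductive work-up (Criegee pathway), in which the monosubstituted alkene should react far faster than the trialkoxyarenes or benzyl ethers, the dye marks the end-point, and the anhydrous base-free sequence should preserve the silyl ether and the α-stereocentre.

**Step 8**
Reactants: 15 aldehyde; 16 (methoxymethyl)triphenylphosphonium chloride
Product: 17 {[(1S,2R)-2-[(benzyloxy)methyl]-1-[4-(benzyloxy)-3,5-dimethoxyphenyl]-4-methoxybut-3-en-1-yl]oxy}trimethylsilane (E/Z mixture)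
Conditions: 16, KN(SiMe3)2, THF, 0 °C; then 15, −78 → 0 °C
Reagents that add atoms: none
Why: Wittig methoxymethylenation, in which the non-stabilised ylide should add to the formyl group at −78 °C faster than it enolises it, so that the α-stereocentre (future C4) and the β-silyloxy group survive.

**Step 9**
Reactants: 17 silyl ether enol ether; 2 4-(benzyloxy)-3,5-dimethoxybenzaldehyde
Product: 19 (2R,3S,4R,5S)-4-[(benzyloxy)methyl]-2,5-bis[4-(benzyloxy)-3,5-dimethoxyphenyl]oxolane-3-carbaldehyde, via methyl trimethylsilyl acetal 18 (not isolated)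
Conditions: 2 (1.3 equiv), TMSOTf (0.2 equiv), 2,6-di-tert-butyl-4-methylpyridine (0.3 equiv), 4 Å MS, CH2Cl2, −78 °C; Et3N, −78 °C; then citrate buffer (pH 5)/THF, 0 °C
Reagents that add atoms: none
Why: TMSOTf silylates aldehyde 2, the silyl ether oxygen of 17 adds and hexamethyldisiloxane departs to leave the aryl-stabilised E-oxocarbenium ion O1=C2, which the nucleophilic enol ether carbon C3 attacks to close the oxolane; the methoxycarbenium ion left at C3a takes the siloxane back as acetal 18 with release of TMSOTf, and buffered hydrolysis unveils the formyl group. The closest known reaction type is the Lewis acid rearrangement of cyclic vinyl acetals (4,5-dihydro-1,3-dioxepines) to cis-2-substituted oxolane-3-carbaldehydes, a Prins/Mukaiyama-type oxocarbenium–enol ether cyclisation, here combined with the aldehyde–trimethylsilyl ether condensation of the silyl-modified Sakurai reaction. The ring closes in a five-membered mode that is exo to the enol ether double bond and endo to the O1=C2 bond (5-enolexo-endo-trig), which cationic closures of this kind tolerate. C2 should be set by the E geometry of the oxocarbenium ion together with an envelope in which the C5 aryl and C4 benzyloxymethyl groups are pseudo-equatorial, so that C3 bonds to the face giving the 2,5-cis diaryl arrangement. C3 should be set by the C4 stereocentre, whose C–H bond eclipses the enol ether (allylic 1,3-strain, stronger for the Z isomer), so that C3a ends trans to C4a and therefore cis to the C2 aryl group for either enol ether geometry. The step needs regioselectivity (closure through C3, not six-membered closure through C3a or an oxonia-Cope shift), secured by the methoxy group that makes C3 the nucleophilic terminus; chemoselectivity over proton-induced closure to a 2-methoxyoxolane, secured by the hindered pyridine base and sieves; and kinetic control, secured by −78 °C, substoichiometric triflate and the amine quench.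

**Step 10**
Reactants: 19 oxolane-3-carbaldehyde (crude, not chromatographed)
Product: 20 [(2R,3R,4R,5S)-4-[(benzyloxy)methyl]-2,5-bis[4-(benzyloxy)-3,5-dimethoxyphenyl]oxolan-3-yl]methanol
Conditions: NaBH4, MeOH/CH2Cl2, −40 → 0 °C
Reagents that add atoms: none
Why: Borohydride reduction of the formyl group at low temperature is much faster than its enolisation, so C3 should stay cis to the C2 aryl group, and any acetal 18 that survived the work-up is methanolysed under the same conditions and converges on 20.

**Step 11**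
Reactants: 20 tribenzyl ether
Product: 21 [(2R,3R,4R,5S)-2,5-bis(4-hydroxy-3,5-dimethoxyphenyl)oxolane-3,4-diyl]dimethanol
Conditions: H2 (1 atm), 10% Pd/C, EtOAc/MeOH, rt
Reagents that add atoms: none
Why: Catalytic hydrogenolysis should cleave the two aryl benzyl ethers and the primary alkyl benzyl ether under neutral conditions before the more hindered ring benzylic C–O bonds react, and it avoids the acid- or base-induced quinone methide epimerisation at C2 and C5.

**Compound list**

1 | syringaldehyde (4-hydroxy-3,5-dimethoxybenzaldehyde) | COc1cc(C=O)cc(OC)c1O | starting material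
2 | 4-(benzyloxy)-3,5-dimethoxybenzaldehyde | COc1cc(C=O)cc(OC)c1OCc2ccccc2 | intermediate
3 | (S)-4-benzyl-2-oxazolidinone | O=C1N[C@@H](Cc2ccccc2)CO1 | starting material
4 | (E)-crotonyl chloride | C/C=C/C(=O)Cl | starting material
5 | N-lithio-(S)-4-benzyl-2-oxazolidinone, formed in the flask | [Li]N1C(=O)OC[C@@H]1Cc2ccccc2 | intermediate
6 | (S)-4-benzyl-3-[(E)-but-2-enoyl]oxazolidin-2-one | C/C=C/C(=O)N1C(=O)OC[C@@H]1Cc2ccccc2 | intermediate
7 | dibutylboron Z(O)-dienolate of 6, formed in the flask | C=C/C=C(\OB(CCCC)CCCC)N1C(=O)OC[C@@H]1Cc2ccccc2 | intermediate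
8 | O-dibutylboryl aldolate of 9, formed in the flask | COc1cc([C@@H](OB(CCCC)CCCC)[C@H](C=C)C(=O)N2C(=O)OC[C@@H]2Cc3ccccc3)cc(OC)c1OCc4ccccc4 | intermediate
9 | (S)-4-benzyl-3-[(2S,3S)-3-[4-(benzyloxy)-3,5-dimethoxyphenyl]-2-ethenyl-3-hydroxypropanoyl]oxazolidin-2-one | COc1cc([C@@H](O)[C@H](C=C)C(=O)N2C(=O)OC[C@@H]2Cc3ccccc3)cc(OC)c1OCc4ccccc4 | intermediate
10 | (1S,2R)-1-[4-(benzyloxy)-3,5-dimethoxyphenyl]-2-ethenylpropane-1,3-diol | COc1cc([C@@H](O)[C@@H](CO)C=C)cc(OC)c1OCc2ccccc2 | intermediate
11 | (4S,5R)-4-[4-(benzyloxy)-3,5-dimethoxyphenyl]-2,2-dibutyl-5-ethenyl-1,3,2-dioxastanninane, formed in the flask | COc1cc([C@H]2O[Sn](CCCC)(CCCC)OC[C@H]2C=C)cc(OC)c1OCc3ccccc3 | intermediate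
12 | (1S,2R)-2-[(benzyloxy)methyl]-1-[4-(benzyloxy)-3,5-dimethoxyphenyl]but-3-en-1-ol | COc1cc([C@@H](O)[C@@H](COCc2ccccc2)C=C)cc(OC)c1OCc3ccccc3 | intermediate
13 | trimethylsilyl ether of 12, (1S,2R) | COc1cc([C@@H](O[Si](C)(C)C)[C@@H](COCc2ccccc2)C=C)cc(OC)c1OCc3ccccc3 | intermediate
14 | 1,2,4-trioxolane (ozonide) of 13, epimers at the trioxolane carbon, formed in the flask | COc1cc([C@@H](O[Si](C)(C)C)[C@@H](COCc2ccccc2)C3OCOO3)cc(OC)c1OCc4ccccc4 | intermediate
15 | (2R,3S)-2-[(benzyloxy)methyl]-3-[4-(benzyloxy)-3,5-dimethoxyphenyl]-3-[(trimethylsilyl)oxy]propanal | COc1cc([C@@H](O[Si](C)(C)C)[C@@H](COCc2ccccc2)C=O)cc(OC)c1OCc3ccccc3 | intermediate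
16 | (methoxymethyl)triphenylphosphonium chloride | COC[P+](c1ccccc1)(c2ccccc2)c3ccccc3.[Cl-] | starting material
17 | {[(1S,2R)-2-[(benzyloxy)methyl]-1-[4-(benzyloxy)-3,5-dimethoxyphenyl]-4-methoxybut-3-en-1-yl]oxy}trimethylsilane, E/Z mixture, E drawn | COc1cc([C@@H](O[Si](C)(C)C)[C@@H](COCc2ccccc2)/C=C/OC)cc(OC)c1OCc3ccccc3 | intermediate
18 | methyl trimethylsilyl acetal of 19 at C3a, epimers at the acetal carbon, formed in the flask | COc1cc([C@H]2O[C@@H](c3cc(OC)c(OCc4ccccc4)c(OC)c3)[C@@H](C(OC)O[Si](C)(C)C)[C@@H]2COCc5ccccc5)cc(OC)c1OCc6ccccc6 | intermediate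
19 | (2R,3S,4R,5S)-4-[(benzyloxy)methyl]-2,5-bis[4-(benzyloxy)-3,5-dimethoxyphenyl]oxolane-3-carbaldehyde (2,3-cis, 3,4-trans, 4,5-trans) | COc1cc([C@H]2O[C@@H](c3cc(OC)c(OCc4ccccc4)c(OC)c3)[C@@H](C=O)[C@@H]2COCc5ccccc5)cc(OC)c1OCc6ccccc6 | intermediate
20 | [(2R,3R,4R,5S)-4-[(benzyloxy)methyl]-2,5-bis[4-(benzyloxy)-3,5-dimethoxyphenyl]oxolan-3-yl]methanol | COc1cc([C@H]2O[C@@H](c3cc(OC)c(OCc4ccccc4)c(OC)c3)[C@@H](CO)[C@@H]2COCc5ccccc5)cc(OC)c1OCc6ccccc6 | intermediate
21 | [(2R,3R,4R,5S)-2,5-bis(4-hydroxy-3,5-dimethoxyphenyl)oxolane-3,4-diyl]dimethanol (2,5-cis diaryl, 2,3-cis, 3,4-trans, 4,5-trans) | COc1cc([C@H]2O[C@@H](c3cc(OC)c(O)c(OC)c3)[C@@H](CO)[C@@H]2CO)cc(OC)c1O | target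

**Step count and risks**

Total: 11 steps. Longest linear sequence: 10 steps (steps 2 to 11, from 3 and 4). Step 1 is a one-step branch that supplies aldehyde 2 to steps 3 and 9.

Steps most likely to fail:

**Step 9.** The condensation of aldehyde and silyl ether may lose out to proton-initiated closure of the silyloxy oxygen onto the enol ether. The oxocarbenium ion may also form too slowly from the free aldehyde, so that the enol ether is consumed otherwise, and facial selectivity at C2 and C3 may erode if the closure becomes reversible. The fallback forms O1–C2 before ionisation; it sets out from 17 and returns at 20.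
- K2CO3 in MeOH at 0 °C should remove the silyl group to give the hydroxy enol ether F1.
- Acylation with 4-(benzyloxy)-3,5-dimethoxybenzoyl chloride (Et3N, DMAP, CH2Cl2) should give the benzoate ester F2.
- Reductive acetylation (i-Bu2AlH, CH2Cl2, −78 °C; then Ac2O, pyridine, DMAP) should give the α-acetoxy ether F3.
- BF3·OEt2 or TMSOTf at −78 °C should ionise F3 to the same oxocarbenium ion (segment-coupling Prins-type closure), with acetate returning to C3a to give the acetoxy methyl acetal F4.
- NaBH4 in MeOH should then unmask and reduce F4 to 20.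

**Step 8.** The basic ylide may deprotonate aldehyde 15, with epimerisation at the future C4 or β-elimination of silanolate towards a cinnamaldehyde. The fallback never passes through an aldehyde with an adjacent stereocentre and also avoids ozone; it sets out from 13 and returns at 19.
- Hydroboration–oxidation (9-BBN, THF; then NaBO3·4H2O) should give the primary alcohol F5.
- Dess–Martin periodinane buffered with NaHCO3 should give the homologous aldehyde F6.
- TESOTf and Et3N in CH2Cl2 at 0 °C should give the triethylsilyl enol ether F7.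
- Under the conditions of step 9 with 2, F7 should add to the oxocarbenium ion in a Mukaiyama-type closure and lose its silyl group, giving 19 directly.

**Step 5.** The alkylation may fail to discriminate between the two hydroxyl groups, with benzylation at the benzylic oxygen or at both. The fallback differentiates the oxygens by order of events; it sets out from 9 and returns at 12.
- TESOTf and 2,6-lutidine should give the triethylsilyl ether F8.
- LiBH4 should remove the auxiliary to give the primary alcohol F9.
- Benzylation without an alkoxide (2-benzyloxy-1-methylpyridinium triflate, MgO, PhCF3, 85 °C), which excludes silyl migration, should give the benzyl ether F10.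
- Bu4NF buffered with AcOH in THF should then free the secondary alcohol to give 12.

**Further compounds**

F1 | step 9 | (1S,2R)-2-[(benzyloxy)methyl]-1-[4-(benzyloxy)-3,5-dimethoxyphenyl]-4-methoxybut-3-en-1-ol (E drawn) | COc1cc([C@@H](O)[C@@H](COCc2ccccc2)/C=C/OC)cc(OC)c1OCc3ccccc3
F2 | step 9 | 4-(benzyloxy)-3,5-dimethoxybenzoate ester of F1 | COc1cc([C@@H](OC(=O)c2cc(OC)c(OCc3ccccc3)c(OC)c2)[C@@H](COCc4ccccc4)/C=C/OC)cc(OC)c1OCc5ccccc5
F3 | step 9 | α-acetoxy ether from F2 (acetoxy(aryl)methyl ether of F1, epimers at the acetal carbon) | COc1cc([C@@H](OC(OC(C)=O)c2cc(OC)c(OCc3ccccc3)c(OC)c2)[C@@H](COCc4ccccc4)/C=C/OC)cc(OC)c1OCc5ccccc5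
F4 | step 9 | acetoxy methyl acetal of 19 at C3a (epimers at the acetal carbon) | COc1cc([C@H]2O[C@@H](c3cc(OC)c(OCc4ccccc4)c(OC)c3)[C@@H](C(OC)OC(C)=O)[C@@H]2COCc5ccccc5)cc(OC)c1OCc6ccccc6
F5 | step 8 | (3R,4S)-3-[(benzyloxy)methyl]-4-[4-(benzyloxy)-3,5-dimethoxyphenyl]-4-[(trimethylsilyl)oxy]butan-1-ol | COc1cc([C@@H](O[Si](C)(C)C)[C@@H](COCc2ccccc2)CCO)cc(OC)c1OCc3ccccc3
F6 | step 8 | (3R,4S)-3-[(benzyloxy)methyl]-4-[4-(benzyloxy)-3,5-dimethoxyphenyl]-4-[(trimethylsilyl)oxy]butanal | COc1cc([C@@H](O[Si](C)(C)C)[C@@H](COCc2ccccc2)CC=O)cc(OC)c1OCc3ccccc3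
F7 | step 8 | triethylsilyl enol ether of F6 (Z drawn, E/Z mixture expected) | COc1cc([C@@H](O[Si](C)(C)C)[C@@H](COCc2ccccc2)/C=C\O[Si](CC)(CC)CC)cc(OC)c1OCc3ccccc3
F8 | step 5 | triethylsilyl ether of 9 | COc1cc([C@@H](O[Si](CC)(CC)CC)[C@H](C=C)C(=O)N2C(=O)OC[C@@H]2Cc3ccccc3)cc(OC)c1OCc4ccccc4
F9 | step 5 | (2R,3S)-3-[4-(benzyloxy)-3,5-dimethoxyphenyl]-2-ethenyl-3-[(triethylsilyl)oxy]propan-1-ol | COc1cc([C@@H](O[Si](CC)(CC)CC)[C@@H](CO)C=C)cc(OC)c1OCc2ccccc2
F10 | step 5 | triethylsilyl ether of 12 | COc1cc([C@@H](O[Si](CC)(CC)CC)[C@@H](COCc2ccccc2)C=C)cc(OC)c1OCc3ccccc3
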